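(The readings stem from a simulated flask with made-up constants; the scatter is artificial.)

Start from Friday's leftover: at 60.0 min, 76.1% of the charged starting complex stands as something other than complex with two exchanged. Follow one charged molecule. Its chance of standing two-exchanged at that clock is the percent read, and on Friday that chance is higher than on Monday, with more incoming ligand.

| flask | starting complex | incoming ligand | remark | time |
|---|---|---|---|---|
| Monday's | 0.80 M (in portions, 4) | 0.79 M | run made earlier; portions every 10 min |  |
| Friday's | 0.80 M (in portions, 4) | 2.8 M | run made earlier; portions every 10 min |  |
| winter | 0.80 M (in portions, 4) | 0.250 M | the portions of starting complex follow each other after 10 min, the first at the start | 80 min |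
| summer | 0.80 M (in portions, 4) | 0.800 M | the portions of starting complex follow each other after 10 min, the first at the start | 80 min |
| autumn | 0.80 M (in portions, 4) | 3.00 M | the portions of starting complex follow each other after 10 min, the first at the start | 80 min |
| dawn | 0.80 M (in portions, 4) | 1.50 M | the portions of starting complex follow each other after 10 min, the first at the start | 80 min |

- Monday's (time / min: complex with two exchanged / %): 15.0: 2.6; 30.0: 6.3; 40.0: 6.7; 60.0: 5.8
- Friday's (time / min: complex with two exchanged / %): 5.00: 4.7; 10.0: 9.3; 25.0: 20.6; 60.0: 23.9

(scatter of a reading: 0.3 percentage points)

- the numbers in the tables scatter by 0.3 percentage points (one standard deviation)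

- the flasks put in order of amount of complex with two exchanged, in percent of the starting complex charged, best first, at 80 min (winter / summer / autumn / dawn)
- the amount of complex with two exchanged, in percent of the starting complex charged of the flask you put first, at 80 min
- the amount of complex with two exchanged, in percent of the starting complex charged of the flask you put last, at 80 min

Read how steeply the chance climbs. Do it two ways. Way one takes both runs at one clock, 60.0 min:

n = ln(23.9% / 5.8%) / ln(2.8 M / 0.79 M) = 1.12

Call n the same-clock order: the slope of ln(yield) against ln c(incoming ligand) between two runs with the same charge and portions of starting complex, read at one time, an apparent order. Way two takes highest reading against highest reading: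

m = ln(23.9% / 6.7%) / ln(2.8 M / 0.79 M) = 1.01

Scale from Friday with either:

yield = 23.9% × (c(incoming ligand) / 2.8 M)^n

For autumn, n gives 25.8% and m gives 25.6%. Both start from Friday's reading, so that agreement proves little. Winter parts them: n gives 1.60%, m gives 2.11%.

Way two cheats. Monday's highest reading stands at 40.0 min, Friday's at 60.0 min: two clocks. By 60.0 min Monday's reading has dropped 0.9 percentage points, against a scatter of 0.3 points. Keep n. My reckoning:

autumn 25.8%, dawn 11.9%, summer 5.88%, winter 1.60%

Monday's last reading stands below the one before it, so I expect summer and winter under these lines at 80 min.

The forecast gives autumn > dawn > summer > winter, with 24% first and 0.8% last: “The ligand-rich flask should stay best.” My order is the same. My winter stands higher than its figure.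

The flasks give autumn > dawn > summer > winter, with 24.6% in autumn and 1.06% in winter.

    leaving ligand → by-product carried off (k = 0.0220 min⁻¹)
    complex with one exchanged → side product (k = 0.00890 min⁻¹)
    starting complex + incoming ligand ⇌ leaving ligand + complex with one exchanged (K = 0.780, k = 0.0640 M⁻¹ min⁻¹)
    complex with one exchanged → decomposed reagent (k = 0.0250 min⁻¹)
    complex with one exchanged + incoming ligand ⇌ leaving ligand + complex with two exchanged (K = 0.220, k = 0.0590 M⁻¹ min⁻¹)

Autumn at 80 min leaves 75.4% outside the product, against 76.1% in Friday's reading at 60.0 min. The reckoned 25.8% for autumn stands 1.2 points above the flask. Now take the neighbour: autumn's recipe with 1.2 M of incoming ligand. Scale Friday's reading with n again, and it gives 9.26%. That neighbour flask holds 8.86% of complex with two exchanged at 80 min.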